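Ring A of the target (C4a, C5, C6, C7, C8, C8a) is a phloroglucinol core with five substituents, the C6 acyl side chain sitting between the C5 methoxyl and the free C7 hydroxyl. A vinylketene–ynol ether benzannulation produces exactly this ortho/meta oxygen pattern, so ring A is built last from two non-aromatic pieces. One is a dihydropyran-fused 3-alkoxycyclobutenone, which supplies C7, C8, C8a and C4a with the pyran already attached. The other is a methoxyalkyne carrying the side chain as a silyl-protected carbinol, which supplies C5 and C6. One thermal operation forms C6–C7, C4a–C5 and C7–C8 and gives the fully substituted chroman-7-ol; desilylation and a double DDQ oxidation finish the synthesis.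

Key step: step 6

Remark: the target has no stereocentre; the side-chain carbinol carbon that appears on the way is carried racemic and removed by oxidation, and ketene is taken as a gas stream generated from acetone.

Step 1
Reactants: 1 chloroacetaldehyde dimethyl acetal; 2 4-methoxyphenylacetaldehyde
Product: 4 racemic 4-methoxy-1-(4-methoxyphenyl)but-3-yn-2-ol, via lithium methoxyacetylide 3 (not isolated)
Conditions: Et2NH, n-BuLi (3.0 equiv each per 1), THF, 0 °C; 1 (1.3 equiv), 0 °C→rt; then 2 (1.0 equiv), −78 °C; H2O
Reagents that add atoms: none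
Why: Lithium diethylamide should strip methanol and hydrogen chloride from the chloroacetal and deprotonate the resulting methoxyacetylene, and the lithium acetylide then adds 1,2 to the aldehyde (acetylide–carbonyl addition) fast enough at −78 °C to compete with enolisation; the carbinol centre forms without control, hence racemic, and is erased in step 8.

Step 2
Reactants: 4 racemic 4-methoxy-1-(4-methoxyphenyl)but-3-yn-2-ol
Product: 5 racemic tert-butyl{[4-methoxy-1-(4-methoxyphenyl)but-3-yn-2-yl]oxy}dimethylsilane
Conditions: TBSCl, imidazole, DMF, rt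
Reagents that add atoms: tert-butyldimethylsilyl chloride (TBSCl), CC(C)(C)[Si](C)(C)Cl
Why: Silylation of a secondary propargylic alcohol with a silyl chloride and imidazole is routine, and the buffered medium should spare the acid-labile ynol ether; the stereocentre is untouched.

Step 3
Reactants: 6 ethoxyacetylene; 7 1-bromo-3-methylbut-2-ene
Product: 9 1-ethoxy-5-methylhex-4-en-1-yne, via lithium ethoxyacetylide 8 (not isolated)
Conditions: n-BuLi, THF, −78 °C; then 7, DMPU, −78 °C→rt
Reagents that add atoms: none
Why: Deprotonation of the terminal ynol ether gives a lithium acetylide that should displace bromide at the primary allylic carbon of 7 in the dipolar cosolvent (SN2 alkylation of an acetylide), the hindered tertiary terminus disfavouring SN2′ attack.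

Step 4
Reactants: 9 1-ethoxy-5-methylhex-4-en-1-yne; 10 acetone
Product: 12 3-ethoxy-2-(3-methylbut-2-en-1-yl)cyclobut-2-en-1-one, via ketene 11 (not isolated)
Conditions: 10, hot-filament pyrolysis (ketene lamp, ca. 700 °C); ketene stream into 9, CH2Cl2, 0 °C→rt
Reagents that add atoms: none
Why: Ketene should undergo thermal [2+2] cycloaddition with the 1-alkoxyalkyne, the nucleophilic prenyl-bearing alkyne carbon bonding to the ketene carbonyl carbon, so that the ethoxy group ends at C3 and the prenyl group at C2 of the cyclobutenone, while the unactivated trisubstituted alkene is inert to ketene.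

Step 5
Reactants: 12 3-ethoxy-2-(3-methylbut-2-en-1-yl)cyclobut-2-en-1-one
Product: 14 3,3-dimethyl-2-oxabicyclo[4.2.0]oct-1(6)-en-7-one, via 3-hydroxy-2-(3-methylbut-2-en-1-yl)cyclobut-2-en-1-one 13 (not isolated)
Conditions: TFA–CH2Cl2 (1:1), H2O (1.5 equiv), 0 °C→rt
Reagents that add atoms: water, O
Why: Aqueous acid should hydrolyse the vinylogous ester to the fully enolised 2-prenylcyclobutane-1,3-dione 13, whose enol oxygen then adds in Markovnikov fashion to the protonated prenyl alkene (acid-catalysed 6-endo hydroalkoxylation, the way 2-prenyl-1,3-diones and o-prenylphenols give 2,2-dimethyldihydropyrans); the symmetry of the dione means either oxygen gives the same product.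

Step 6
Reactants: 14 3,3-dimethyl-2-oxabicyclo[4.2.0]oct-1(6)-en-7-one; 5 racemic tert-butyl{[4-methoxy-1-(4-methoxyphenyl)but-3-yn-2-yl]oxy}dimethylsilane
Product: 19 racemic 6-{1-[(tert-butyldimethylsilyl)oxy]-2-(4-methoxyphenyl)ethyl}-5-methoxy-2,2-dimethylchroman-7-ol, via vinylketene 15 (not isolated), via spirocyclic vinylcyclobutenone 16 (not isolated), via dienylketene 17 (not isolated), via cyclohexadienone 18 (not isolated)
Conditions: 14 (1.0 equiv), 5 (1.3 equiv), PhMe (0.4 M), 120 °C, sealed tube
Reagents that add atoms: none
Why: Heating should open 14 by 4π electrocyclic cleavage of its C(=O)–CH2 bond to vinylketene 15, whose ketene C=C adds ynol ether 5 in a [2+2] cycloaddition (C6–C7 and C4a–C5) to give spirocyclic vinylcyclobutenone 16; a second 4π opening gives dienylketene 17, which closes to cyclohexadienone 18 (C7–C8) and enolises to phenol 19. The closest known reaction type is the Danheiser benzannulation of cyclobutenones with alkoxyalkynes to resorcinol monoethers. Ring A is closed by thermal 6π electrocyclisation of the dienylketene as a six-membered all-carbon ring, while the dihydropyran ring is carried intact from 14 and ends fused at C4a–C8a. No stereocentre is created: the carbinol centre comes racemic from 5 and the spiro centre of 16 is lost on ring opening. The step needs the regiochemistry of the ketene–alkyne union, which the polarisation of the ynol ether secures, because its carbon remote from oxygen attacks the ketene carbonyl carbon, so the carbinol-bearing carbon becomes C6 next to the new C7 hydroxyl and the methoxy carbon becomes C5. The methoxy group has no β-hydrogen and so keeps the alkyne from retro-ene fragmentation at this temperature, and any aryl ester formed from 19 and a second vinylketene can be returned to the phenol with K2CO3 in MeOH.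

Step 7
Reactants: 19 racemic 6-{1-[(tert-butyldimethylsilyl)oxy]-2-(4-methoxyphenyl)ethyl}-5-methoxy-2,2-dimethylchroman-7-ol
Product: 20 racemic 6-[1-hydroxy-2-(4-methoxyphenyl)ethyl]-5-methoxy-2,2-dimethylchroman-7-ol
Conditions: TBAF, AcOH (1.5 equiv each), THF, 0 °C→rt
Reagents that add atoms: none
Why: Fluoride should cleave the hindered secondary benzylic silyl ether (fluoride-mediated desilylation), and the acetic acid buffer keeps the phenoxide concentration low so that expulsion of the benzylic oxygen towards an o-quinone methide is not set off; the carbinol remains racemic.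

Step 8
Reactants: 20 racemic 6-[1-hydroxy-2-(4-methoxyphenyl)ethyl]-5-methoxy-2,2-dimethylchroman-7-ol
Product: 22 1-(7-hydroxy-5-methoxy-2,2-dimethyl-2H-chromen-6-yl)-2-(4-methoxyphenyl)ethan-1-one, via 1-(7-hydroxy-5-methoxy-2,2-dimethylchroman-6-yl)-2-(4-methoxyphenyl)ethan-1-one 21 (not isolated)
Conditions: DDQ (1.1 equiv), 1,4-dioxane, rt; then DDQ (1.3 equiv), 90 °C
Reagents that add atoms: none
Why: DDQ should abstract hydride from the carbinol carbon ortho to the free C7 hydroxyl at room temperature (quinone dehydrogenation of an o-hydroxybenzylic alcohol) to give the chelated ketone 21, and on heating from C4, which is para to that hydroxyl and ortho to the C5 methoxyl, with loss of the C3 proton (the usual DDQ dehydrogenation of a 2,2-dimethylchroman to the 2H-chromene); the only stereocentre disappears in the first oxidation.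

Compound list
1 | chloroacetaldehyde dimethyl acetal (2-chloro-1,1-dimethoxyethane) | COC(CCl)OC | starting material
2 | 4-methoxyphenylacetaldehyde | COc1ccc(CC=O)cc1 | starting material
3 | lithium methoxyacetylide | [Li]C#COC | intermediate
4 | racemic 4-methoxy-1-(4-methoxyphenyl)but-3-yn-2-ol | COC#CC(O)Cc1ccc(OC)cc1 | intermediate
5 | racemic tert-butyl{[4-methoxy-1-(4-methoxyphenyl)but-3-yn-2-yl]oxy}dimethylsilane | COC#CC(O[Si](C)(C)C(C)(C)C)Cc1ccc(OC)cc1 | intermediate
6 | ethoxyacetylene | CCOC#C | starting material
7 | 1-bromo-3-methylbut-2-ene | CC(C)=CCBr | starting material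
8 | lithium ethoxyacetylide | [Li]C#COCC | intermediate
9 | 1-ethoxy-5-methylhex-4-en-1-yne | CCOC#CCC=C(C)C | intermediate
10 | acetone | CC(C)=O | starting material
11 | ketene | C=C=O | intermediate
12 | 3-ethoxy-2-(3-methylbut-2-en-1-yl)cyclobut-2-en-1-one | CCOC1=C(CC=C(C)C)C(=O)C1 | intermediate
13 | 3-hydroxy-2-(3-methylbut-2-en-1-yl)cyclobut-2-en-1-one (enol of 2-prenylcyclobutane-1,3-dione) | OC1=C(CC=C(C)C)C(=O)C1 | intermediate
14 | 3,3-dimethyl-2-oxabicyclo[4.2.0]oct-1(6)-en-7-one | CC1(C)CCC2=C(O1)CC2=O | intermediate
15 | 2-(6,6-dimethyl-2-methylideneoxan-3-ylidene)ethen-1-one (vinylketene) | O=C=C1CCC(C)(C)OC1=C | intermediate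
16 | 2-{1-[(tert-butyldimethylsilyl)oxy]-2-(4-methoxyphenyl)ethyl}-3-methoxy-7,7-dimethyl-5-methylidene-6-oxaspiro[3.5]non-2-en-1-one (racemic, mixture of diastereomers) | O=C1C(C(O[Si](C)(C)C(C)(C)C)Cc2ccc(OC)cc2)=C(OC)C13CCC(C)(C)OC3=C | intermediate
17 | racemic 2-{1-[(tert-butyldimethylsilyl)oxy]-2-(4-methoxyphenyl)ethyl}-3-(6,6-dimethyl-2-methylideneoxan-3-ylidene)-3-methoxyprop-1-en-1-one (dienylketene) | O=C=C(C(O[Si](C)(C)C(C)(C)C)Cc1ccc(OC)cc1)C(OC)=C1CCC(C)(C)OC1=C | intermediate
18 | racemic 6-{1-[(tert-butyldimethylsilyl)oxy]-2-(4-methoxyphenyl)ethyl}-5-methoxy-2,2-dimethyl-3,4-dihydro-2H-chromen-7(8H)-one | O=C1CC2=C(CCC(C)(C)O2)C(OC)=C1C(O[Si](C)(C)C(C)(C)C)Cc1ccc(OC)cc1 | intermediate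
19 | racemic 6-{1-[(tert-butyldimethylsilyl)oxy]-2-(4-methoxyphenyl)ethyl}-5-methoxy-2,2-dimethylchroman-7-ol | COc1ccc(CC(O[Si](C)(C)C(C)(C)C)c2c(O)cc3c(c2OC)CCC(C)(C)O3)cc1 | intermediate
20 | racemic 6-[1-hydroxy-2-(4-methoxyphenyl)ethyl]-5-methoxy-2,2-dimethylchroman-7-ol | COc1ccc(CC(O)c2c(O)cc3c(c2OC)CCC(C)(C)O3)cc1 | intermediate
21 | 1-(7-hydroxy-5-methoxy-2,2-dimethylchroman-6-yl)-2-(4-methoxyphenyl)ethan-1-one | COc1ccc(CC(=O)c2c(O)cc3c(c2OC)CCC(C)(C)O3)cc1 | intermediate
22 | 1-(7-hydroxy-5-methoxy-2,2-dimethyl-2H-chromen-6-yl)-2-(4-methoxyphenyl)ethan-1-one | COc1ccc(CC(=O)c2c(O)cc3c(c2OC)C=CC(C)(C)O3)cc1 | target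

Total step count: 8 steps.
Longest linear sequence: 6 steps (steps 3, 4, 5, 6, 7, 8, from ethoxyacetylene 6); the alkyne branch (steps 1, 2) joins at step 6.

Steps most likely to fail

1. Step 6. The vinylogous-ester resonance of 14 may slow the electrocyclic ring opening. At the temperature then needed, the ynol ether could oligomerise, or the product could lose silanol from the benzylic position next to the free phenol (o-quinone methide formation). The fallback generates the same vinylketene 15 near room temperature without a cyclobutenone. It sets out from 7: alkylation of ethyl acetoacetate with 7 (NaOEt, EtOH) should give racemic ethyl 2-acetyl-5-methylhex-4-enoate F1. SnCl4 in CH2Cl2 at 0 °C should close the enol oxygen onto the prenyl group to give ethyl 2,2,6-trimethyl-3,4-dihydro-2H-pyran-5-carboxylate F2. Saponification (KOH, aqueous EtOH, then careful acidification) should give 2,2,6-trimethyl-3,4-dihydro-2H-pyran-5-carboxylic acid F3. 1-Chloro-N,N,2-trimethylprop-1-en-1-amine in CH2Cl2 should convert this under neutral conditions into 2,2,6-trimethyl-3,4-dihydro-2H-pyran-5-carbonyl chloride F4. Slow addition of F4 to Et3N and 5 in toluene (rt, then 80 °C) should form 15 by 1,4-dehydrochlorination, that is, deprotonation of the C6 methyl group of the activated acyl species. 15 then runs through 16, 17 and 18 as in the main route, and the fallback rejoins at 19.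

2. Step 5. The strained 1,3-dione enol 13 may suffer hydrolytic ring cleavage (retro-Claisen opening to a β-keto acid), or the tertiary cation may be diverted before an oxygen captures it. The fallback sets out from 12 and never passes through the free dione. Mukaiyama hydration of the trisubstituted alkene (Co(acac)2 cat., PhSiH3, O2, i-PrOH, rt) should give 3-ethoxy-2-(3-hydroxy-3-methylbutyl)cyclobut-2-en-1-one F5. PPTS (cat.) in toluene at 80 °C over 4 Å molecular sieves should then exchange the ethoxy group of the vinylogous ester for the tertiary hydroxyl by intramolecular addition–elimination. The fallback rejoins the route at 14.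

3. Step 8. Hydride abstraction from C4 may stall once the chelated C6 acyl group has deactivated ring A, or the electron-rich free phenol may be over-oxidised during prolonged heating with the quinone. The fallback sets out from 19 and dehydrogenates first, while ring A is most electron-rich. DDQ (1.1 equiv, 1,4-dioxane, rt) should give racemic 6-{1-[(tert-butyldimethylsilyl)oxy]-2-(4-methoxyphenyl)ethyl}-5-methoxy-2,2-dimethyl-2H-chromen-7-ol F6 by way of the para-quinone methide. TBAF buffered with AcOH (THF, 0 °C→rt) should give racemic 6-[1-hydroxy-2-(4-methoxyphenyl)ethyl]-5-methoxy-2,2-dimethyl-2H-chromen-7-ol F7. Activated MnO2 (CH2Cl2, rt) should then oxidise the benzylic carbinol on the surface oxidant, and the fallback arrives at 22.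

Further compounds
F1 | step 6 | racemic ethyl 2-acetyl-5-methylhex-4-enoate | CCOC(=O)C(CC=C(C)C)C(C)=O
F2 | step 6 | ethyl 2,2,6-trimethyl-3,4-dihydro-2H-pyran-5-carboxylate | CCOC(=O)C1=C(C)OC(C)(C)CC1
F3 | step 6 | 2,2,6-trimethyl-3,4-dihydro-2H-pyran-5-carboxylic acid | CC1=C(C(=O)O)CCC(C)(C)O1
F4 | step 6 | 2,2,6-trimethyl-3,4-dihydro-2H-pyran-5-carbonyl chloride | CC1=C(C(=O)Cl)CCC(C)(C)O1
F5 | step 5 | 3-ethoxy-2-(3-hydroxy-3-methylbutyl)cyclobut-2-en-1-one | CCOC1=C(CCC(C)(C)O)C(=O)C1
F6 | step 8 | racemic 6-{1-[(tert-butyldimethylsilyl)oxy]-2-(4-methoxyphenyl)ethyl}-5-methoxy-2,2-dimethyl-2H-chromen-7-ol | COc1ccc(CC(O[Si](C)(C)C(C)(C)C)c2c(O)cc3c(c2OC)C=CC(C)(C)O3)cc1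
F7 | step 8 | racemic 6-[1-hydroxy-2-(4-methoxyphenyl)ethyl]-5-methoxy-2,2-dimethyl-2H-chromen-7-ol | COc1ccc(CC(O)c2c(O)cc3c(c2OC)C=CC(C)(C)O3)cc1
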